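The rate constants are invented; the run is a simulation.

Whatever went in as substrate stayed in the flask as free substrate, dormant form, decomposition product or an adduct, and each adduct held one more reagent than the one below it.

common to all: time 6.0 d

|  | substrate | reagent | temperature | remark |
|---|---|---|---|---|
| blue | 0.050 M | 1.10 equiv (fed, over 4.0 d) | 80 °C | all else is in the flask from the start; the feed brings no volume worth counting |
| violet | 0.050 M | 1.10 equiv | 80 °C | everything together at the start |
| ochre | 0.050 M (fed, over 4.0 d) | 1.10 equiv | 80 °C | all else is in the flask from the start; the feed brings no volume worth counting |
| amber | 0.050 M | 1.10 equiv |  | everything together at the start at 40 °C, warmed to 80 °C at 4.0 d |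
| red | 0.050 M (fed, over 4.0 d) | 1.10 equiv |  | the addition at 40 °C, then warmed to 80 °C; the feed brings no volume worth counting |

    reagent + first product → bis adduct (k1 = 1.94 M⁻¹ h⁻¹, Ea1 = 68.0 kJ mol⁻¹)
    reagent + bis adduct → triple product (k2 = 0.230 M⁻¹ h⁻¹, Ea2 = 73.0 kJ mol⁻¹)
    substrate + reagent → first product (k3 = 0.637 M⁻¹ h⁻¹, Ea3 = 65.0 kJ mol⁻¹)
    substrate ⇌ dormant form (K4 = 5.0, k4 = 0.118 h⁻¹, Ea4 = 118 kJ mol⁻¹, ΔH4 = −56.0 kJ mol⁻¹)
    substrate → decomposition product (k5 = 3.32 × 10⁻⁵ h⁻¹, Ea5 = 127 kJ mol⁻¹)
    (constants at 80 °C)

- the flask with the highest amount of triple product, in percent of the substrate charged ("all alike" if they lie within 1.5 percentage points) (blue / violet / ochre / amber / red / all alike)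
- final triple product, as a percentage of the substrate charged, in blue
- final triple product, as a percentage of the substrate charged, in violet
- final triple product, as a percentage of the substrate charged, in ochre
- final triple product, as a percentage of the substrate charged, in amber
- final triple product, as a percentage of the substrate charged, in red

- at 80 °C the constants are as listed, elsewhere as the activation energies and enthalpies make them

I wrote this note for the bench before any run had finished. With reagent held at its charge of 0.0550 M, step 2 is pseudo-first-order, and bis adduct in violet has a half-life of 2.3 d. The number I carried was the count of bis adduct half-lives that fit into the hot days, reagent taken as charged. Red has 2.00 d hot, so its count is 0.876; I set its days at 40 °C to zero as a simplification. Violet's count is 2.63, higher than red's, and amber's equals red's.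

Free substrate in violet has a half-life of 0.24 d by the forward step to dormant form, shorter than the 0.82 d by step 3, so I expected dormant form at 5.0 times free substrate once equilibrium held. Leave the hot days as they are, and expect triple product to lag behind bis adduct. I ranked violet first, with its substrate there from the start, then ochre, then blue, whose reagent arrives slowly, and amber and red last, without separating those two.

The forecast named violet, with 9% in blue, 14.5% in violet, 13% in ochre, 7.5% in amber and 8% in red, on the ground that “its early burst, before the dormant pool fills, builds bis adduct while reagent is plentiful”. Its order matched mine, but it also put red above amber.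

The run put violet on top, with 7.73% in blue, 12.9% in violet, 10.3% in ochre, 5.34% in amber and 5.05% in red. Violet's own figure moved by 5 points at 0.845 equiv or 1.33 equiv of reagent, with the other amounts and the time held. Red ended with 5.05% triple product beside 22.1% bis adduct at a count of 0.876. The neighbouring flask, red with 2.80 equiv of reagent, has a count of 2.23, and after 6.00 d it held 28.1% triple product beside 29.6% bis adduct.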